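Late in the west run, at 2.50 min, ring plus starting material reads 23.6% of the charge. Call this sum the ceiling, the fraction of the charge that can still end as ring, provided that what fills the rest of the charge is lost for good.

common to all: starting material 0.80 M

| flask | protic impurity | temperature | remark | time |
|---|---|---|---|---|
| west | 0.80 M | −20 °C | the very flask that is asked about, followed so far |  |
| south-east | 0.80 M | −35 °C | run made earlier |  |
| flask | 0.800 M | −20 °C |  | 3.0 min |

- west (time / min: ring / %, starting material / %): 0.667: 15.6, 12.4; 1.33: 18.8, 5.3; 2.00: 21.0, 3.3; 2.50: 20.7, 2.9
- south-east (time / min: ring / %, starting material / %): 1.33: 6.0, 32.2; 3.00: 7.9, 14.4; 4.00: 8.3, 9.8; 5.00: 8.8, 7.0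

(readings scatter by 0.5 percentage points)

- maple: at 3.0 min take out 90% of the ring then present, then wait 50 s
- birch: at 3.0 min add starting material, 50.0% of the amount charged, then wait 50 s
- ash: at 3.0 min raise the temperature by 25 K, then wait 50 s
- cedar: change nothing and wait 50 s more

- ring taken out counts as made
- additions bring no volume worth counting

1. ring, in percent of the starting material first charged, at 3.0 min
2. which option adds most ring ("none" when 2 percentage points or less is all one gets) (maple / birch / ash / cedar / none)
3. ring present, with what was taken out counted in, in percent of the starting material first charged, after ash
4. ring present, with what was taken out counted in, in percent of the starting material first charged, after cedar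

Read the west table row against row, adding the two columns. The sum goes from 28.0% at 0.667 min to 24.1% at 1.33 min, then 24.3% at 2.00 min, and then the ceiling, so the last three rows are level within a scatter of 0.5 percentage points on each reading. Between 1.33 min and 2.50 min ring reads up by 1.9 points and starting material reads down by 2.4 points, so in these readings what leaves the starting material column turns up in the ring column while the rest of the charge stays level.

At its last reading the west flask has 2.9 points of room under the ceiling. My own reckoning therefore puts ring at 3.0 min a little under the ceiling, and on the proviso above cedar and maple can win no more than that room. Birch lifts the ceiling with fresh starting material, worth 50.0% of the charge. Ash can pass the ceiling if the rest of the charge gives something back, and these level sums do not test that, so I leave it open.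

The forecast gives 21.2% for now, 21.7% after cedar and 22.4% after ash, below the ceiling, saying of ash “Little is left to gain”, and it picks birch.

The flask gives 22.1% at 3.0 min, and 23.4% after cedar, under the ceiling. The best option is ash, which adds 23 points against 12 points for birch and reaches 45.2%, which is 22 points above the ceiling.

    starting material → ring (k = 0.0109 s⁻¹, Ea = 76.0 kJ mol⁻¹)
    2 starting material ⇌ open dimer (K = 21.0 M⁻¹, k = 0.0406 M⁻¹ s⁻¹, Ea = 48.0 kJ mol⁻¹, ΔH = −52.0 kJ mol⁻¹)
    starting material + protic impurity → quenched substrate (k = 0.0339 M⁻¹ s⁻¹, Ea = 56.0 kJ mol⁻¹)
    (constants at −20 °C)

At 3.00 min the flask's rest of the charge is open dimer, a resting state of the starting material, at 33.2%, and quenched substrate at 42.3%. The first of these forms by a step that runs both ways. Take the same reckoning to the neighbour at −35 °C: the south-east reading at 3.00 min gives a ceiling of 22.3%, and that flask shows ring at 7.43% with starting material at 14%. In that neighbour at 3.00 min, open dimer stands at 49.6%, above quenched substrate at 28.5%.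

All runs are simulated on assumed constants, noise included.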